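The synthesis rests on cutting the 2,2-dimethyl-2H-pyran ring at C4–C4a and O1–C2, and the cyclohexene into a chalcone and (E)-β-ocimene. The key step fuses the pyran ring onto 2',6'-dihydroxy-4'-methoxyacetophenone with prenal in one operation: C-alkenylation to an o-quinone methide, then oxa-6π electrocyclisation. It exploits the local C2 symmetry of the benzene ring, whose two OH/CH pairs beside the OMe-bearing carbon are equivalent, so only one chromene can form. The annulation desymmetrises this ring and ties back one phenol without a protecting group. It leaves the single chelating 7-OH that steers the later boron-promoted, enantioselective endo Diels–Alder reaction. The precursor is thus a plain, achiral acetophenone.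

Key step: step 1

Assumption on the ligand: VANOL is taken as whichever enantiomer exposes the enone face that is needed. The two enantiomers are equally available.

Assumption on the diene: (E)-β-ocimene is bought as the E-enriched commercial terpene. Any (Z)-isomer in it cannot reach the s-cis conformation and stays a spectator.

Step 1
Reactants: 1 2',6'-dihydroxy-4'-methoxyacetophenone; 2 3-methylbut-2-enal (prenal)
Product: 4 1-(7-hydroxy-5-methoxy-2,2-dimethyl-2H-chromen-8-yl)ethanone, via o-quinone methide 3 (not isolated)
Conditions: 2 (1.1 equiv), ethylenediammonium diacetate (EDDA, 20 mol %), toluene, reflux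
Reagents that add atoms: none
Why: EDDA activates prenal as an iminium species, whose C1 is attacked by the electron-rich C3 of 1 (Knoevenagel/aldol-type C–C bond formation, the future C4–C4a bond), and loss of the amine gives the (Z)-o-quinone methide 3, a 1-oxatriene. Thermal disrotatory oxa-6π electrocyclisation of 3 then forms the O1–C2 bond, closes the six-membered 2H-pyran ring and restores aromaticity, which drives the sequence forward. The closest known reaction type is the amine- or base-mediated formal [3+3] chromene annulation of resorcinols and acylphloroglucinols with α,β-unsaturated aldehydes. No stereocentre is formed, because C2 carries two methyl groups. Regioselectivity is secured by the substrate: C3/C5 and the two hydroxyls are equivalent through the local C2 axis C1–C4, and each CH has only one free OH beside it (the other neighbour is the capped 4-OMe), so every productive pathway gives the same 8-acetyl-7-hydroxy-5-methoxy isomer. Mono-annulation is secured by using about one equivalent of 2 and by the hydrogen bond that locks the remaining OH of 4 to the acetyl group.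

Step 2
Reactants: 4 1-(7-hydroxy-5-methoxy-2,2-dimethyl-2H-chromen-8-yl)ethanone; 5 benzaldehyde
Product: 7 (E)-1-(7-hydroxy-5-methoxy-2,2-dimethyl-2H-chromen-8-yl)-3-phenylprop-2-en-1-one, via aldol adduct 6 (not isolated)
Conditions: KOH (excess), EtOH, rt; then cold 1 M HCl to pH 5
Reagents that add atoms: none
Why: Claisen–Schmidt condensation, in which the potassium enolate of the methyl ketone adds to non-enolisable benzaldehyde to give aldol 6 and E1cB loss of hydroxide gives the conjugated, thermodynamically preferred (E)-enone, while the chromene and the aryl ethers are inert to base.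

Step 3
Reactants: 7 (E)-1-(7-hydroxy-5-methoxy-2,2-dimethyl-2H-chromen-8-yl)-3-phenylprop-2-en-1-one; 8 (E)-β-ocimene
Product: 11 [(1R,2S,6R)-3-methyl-2-(3-methylbut-2-en-1-yl)-6-phenylcyclohex-3-en-1-yl](7-hydroxy-5-methoxy-2,2-dimethyl-2H-chromen-8-yl)methanone (target), via chalcone boron chelate 9 (not isolated), via cycloadduct boron chelate 10 (not isolated)
Conditions: VANOL, B(OPh)3 (1.2 equiv each; the enantiomer of VANOL that gives (1R,2S,6R)-11), 5 Å MS, PhCF3, rt; then 7 and 8 (excess), rt to 40 °C; H2O work-up
Reagents that add atoms: none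
Why: Chiral boron Lewis acid promoted asymmetric Diels–Alder reaction of a 2'-hydroxychalcone, in which 7 displaces phenoxide from the VANOL borate and binds through 7-O and C=O as chelate 9, whose lowered LUMO reacts with the s-cis (E)-diene so that the free CH2 terminus bonds to the β-carbon and the prenyl-bearing terminus to the α-carbon; the (E)-enone fixes the trans C1'/C6' relationship, the endo position of the chelated aroyl group fixes the cis C1'/C2' relationship, and the vaulted biaryl wall of the chosen enantiomer leaves the Cα-Re/Cβ-Re face open, which sets (1'R,2'S,6'R) before hydrolysis of 10 releases 11.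

Compound list
1 | 1-(2,6-dihydroxy-4-methoxyphenyl)ethanone (2',6'-dihydroxy-4'-methoxyacetophenone) | CC(=O)c1c(O)cc(OC)cc1O | starting material
2 | 3-methylbut-2-enal (prenal) | CC(C)=CC=O | starting material
3 | (6Z)-2-acetyl-3-hydroxy-5-methoxy-6-(3-methylbut-2-en-1-ylidene)cyclohexa-2,4-dien-1-one (o-quinone methide) | CC(=O)C1=C(O)C=C(OC)/C(=C/C=C(C)C)C1=O | intermediate
4 | 1-(7-hydroxy-5-methoxy-2,2-dimethyl-2H-chromen-8-yl)ethanone | COc1cc(O)c(C(C)=O)c2OC(C)(C)C=Cc12 | intermediate
5 | benzaldehyde | O=Cc1ccccc1 | starting material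
6 | 3-hydroxy-1-(7-hydroxy-5-methoxy-2,2-dimethyl-2H-chromen-8-yl)-3-phenylpropan-1-one (racemic aldol adduct) | COc1cc(O)c(C(=O)CC(O)c2ccccc2)c2OC(C)(C)C=Cc12 | intermediate
7 | (E)-1-(7-hydroxy-5-methoxy-2,2-dimethyl-2H-chromen-8-yl)-3-phenylprop-2-en-1-one (chromenochalcone) | COc1cc(O)c(C(=O)/C=C/c2ccccc2)c2OC(C)(C)C=Cc12 | intermediate
8 | (E)-β-ocimene, (3E)-3,7-dimethylocta-1,3,6-triene | C=C/C(C)=C/CC=C(C)C | starting material
9 | boron chelate of 7: spiro borate whose boron carries the VANOL diolate, the 7-O phenoxide and the coordinated C=O of the chalcone (axial chirality not shown) | COc1cc2O[B-]3(Oc4c(-c5c(O3)c6ccccc6cc5-c5ccccc5)c(-c5ccccc5)cc5ccccc45)[O+]=C(/C=C/c3ccccc3)c2c2OC(C)(C)C=Cc12 | intermediate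
10 | boron chelate of 11: the same VANOL spiro borate on the (1'R,2'S,6'R) cycloadduct (axial chirality not shown) | COc1cc2O[B-]3(Oc4c(-c5c(O3)c6ccccc6cc5-c5ccccc5)c(-c5ccccc5)cc5ccccc45)[O+]=C([C@@H]3[C@H](CC=C(C)C)C(C)=CC[C@H]3c3ccccc3)c2c2OC(C)(C)C=Cc12 | intermediate
11 | [(1R,2S,6R)-3-methyl-2-(3-methylbut-2-en-1-yl)-6-phenylcyclohex-3-en-1-yl](7-hydroxy-5-methoxy-2,2-dimethyl-2H-chromen-8-yl)methanone; aroyl cis to prenyl and trans to phenyl | COc1cc(O)c(C(=O)[C@@H]2[C@H](CC=C(C)C)C(C)=CC[C@H]2c2ccccc2)c2c1C=CC(C)(C)O2 | target

Total step count: 3. Longest linear sequence: 3 steps (1 → 4 → 7 → 11).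

Steps most likely to fail

Step 3. The risk is erosion of endo/exo and facial selectivity, because a chromene-fused aroyl chelate is an untested fit for the ligand pocket.
- The fallback postpones the pyran ring, so that the cycloaddition runs on a simple mono-protected 2'-hydroxychalcone and the chromene annulation becomes the last step. It sets out from 1 and comes back at 11.
- Compound 1 is mono-protected (MOMCl, K2CO3, acetone) to 1-[2-hydroxy-4-methoxy-6-(methoxymethoxy)phenyl]ethanone F4.
- Condensation with 5 (KOH, EtOH) gives (E)-1-[2-hydroxy-4-methoxy-6-(methoxymethoxy)phenyl]-3-phenylprop-2-en-1-one F5.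
- Cycloaddition with 8 under the same VANOL borate, again of the handedness that exposes the needed face, gives the (1R,2S,6R) O-MOM cycloadduct F6.
- Mild acid (cat. HCl, MeOH, rt) frees (–)-panduratin A F7.
- Treatment of F7 with 2 and EDDA in hot toluene then fuses on the pyran ring. The two OH/CH pairs of F7 interconvert by rotation about the aryl–carbonyl bond, so again only one chromene, 11, can form.

Step 1. The risks are a second annulation at the remaining OH/CH pair, self-condensation of the enal, and slow C-attack by the acyl-deactivated ring.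
- The fallback replaces the condensation by a sigmatropic route. It sets out from 1 and comes back at 4.
- Compound 1 is mono-O-alkylated with 3-chloro-3-methylbut-1-yne (K2CO3, KI, cat. CuI, acetone, reflux) to 1-[2-hydroxy-4-methoxy-6-(2-methylbut-3-yn-2-yloxy)phenyl]ethanone F1.
- Heating F1 (N,N-diethylaniline, 180 °C) triggers an aromatic propargyl Claisen rearrangement to the only free ortho carbon.
- A [1,5]-H shift then gives 3, and oxa-6π closure gives 4.
- Mono-selectivity is settled at the easily controlled O-alkylation stage.

Step 2. The risks are oxa-Michael closure of the chalcone to the flavanone during condensation or acidification, and sluggish enolisation of the hindered, phenoxide-bearing ketone.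
- The fallback masks the phenol so that neither process can occur. It sets out from 4 and comes back at 7.
- Compound 4 is converted (NaH, MOMCl, DMF, 0 °C) into 1-[5-methoxy-7-(methoxymethoxy)-2,2-dimethyl-2H-chromen-8-yl]ethanone F2.
- Condensation with 5 (KOH, EtOH, rt) gives (E)-1-[5-methoxy-7-(methoxymethoxy)-2,2-dimethyl-2H-chromen-8-yl]-3-phenylprop-2-en-1-one F3.
- Brief treatment with cat. HCl in MeOH at rt releases 7.

Further compounds
F1 | step 1 | 1-[2-hydroxy-4-methoxy-6-(2-methylbut-3-yn-2-yloxy)phenyl]ethanone | CC(=O)c1c(O)cc(OC)cc1OC(C)(C)C#C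
F2 | step 2 | 1-[5-methoxy-7-(methoxymethoxy)-2,2-dimethyl-2H-chromen-8-yl]ethanone | COc1cc(OCOC)c(C(C)=O)c2OC(C)(C)C=Cc12
F3 | step 2 | (E)-1-[5-methoxy-7-(methoxymethoxy)-2,2-dimethyl-2H-chromen-8-yl]-3-phenylprop-2-en-1-one | COc1cc(OCOC)c(C(=O)/C=C/c2ccccc2)c2OC(C)(C)C=Cc12
F4 | step 3 | 1-[2-hydroxy-4-methoxy-6-(methoxymethoxy)phenyl]ethanone | CC(=O)c1c(O)cc(OC)cc1OCOC
F5 | step 3 | (E)-1-[2-hydroxy-4-methoxy-6-(methoxymethoxy)phenyl]-3-phenylprop-2-en-1-one | COCOc1cc(OC)cc(O)c1C(=O)/C=C/c1ccccc1
F6 | step 3 | [2-hydroxy-4-methoxy-6-(methoxymethoxy)phenyl][(1R,2S,6R)-3-methyl-2-(3-methylbut-2-en-1-yl)-6-phenylcyclohex-3-en-1-yl]methanone | COCOc1cc(OC)cc(O)c1C(=O)[C@@H]1[C@H](CC=C(C)C)C(C)=CC[C@H]1c1ccccc1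
F7 | step 3 | (–)-panduratin A, (2,6-dihydroxy-4-methoxyphenyl)[(1R,2S,6R)-3-methyl-2-(3-methylbut-2-en-1-yl)-6-phenylcyclohex-3-en-1-yl]methanone | COc1cc(O)c(C(=O)[C@@H]2[C@H](CC=C(C)C)C(C)=CC[C@H]2c2ccccc2)c(O)c1
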